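## The problem

Target 15 is an achiral, fully aromatic naphthalene. It is numbered here so that C1 carries the 4-hydroxyphenyl ring, C2 and C3 the two 2,4-dihydroxybenzoyl groups, C4 a hydrogen, and ring A (C4a to C8a) hydroxyls at C6 and C7. Ring B thus holds three contiguous carbon substituents, with two ortho aroyl groups pressed against the biaryl bond at C1. This crowded C1–C2–C3 edge is the difficulty; the five benzene rings themselves are available as simple building blocks. There is no stereocentre in 15. Any centres that appear in a reduced ring B (C1, C2, C3) vanish on aromatisation and need no control, although C1 will steer C2 and C3 during ring closure. The seven phenols, among them an oxidation-prone catechol and two chelated ortho-hydroxy ketones, would not survive strong base, one-electron oxidants or a quinone oxidant, so they must stay masked to the last step. Each ketone has an aryl group on its outer side and can enolise only toward C2 or C3. That is the enabling feature: C2 and C3 are both alpha carbons of aryl ketones and the C2–C3 bond is the central bond of a 1,4-diketone. Two carbons of like, nucleophilic polarity can therefore be joined by oxidising a dienolate once ring B is taken back to the tetralin level.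

## Retrosynthesis

**15 to 14.** The seven aryl O–H bonds are traced back to seven methyl ethers. Methyl is chosen over benzyl or silyl because it alone tolerates a lithium amide, a divalent copper oxidant, palladium and rhodium catalysis and a quinone dehydrogenation, and because all building blocks are sold in methylated form. The price is one forcing Lewis-acid deprotection at the end, on a substrate that no longer has a stereocentre or an sp3 carbon to damage.

**14 to 12.** No skeletal bond is cut; four hydrogens are restored at C1–C4. Only at the tetralin level are C2 and C3 sp3 alpha carbons able to carry enolates. The forward dehydrogenation is helped by the ring A methoxy groups, which lie para to C4a and C8a and stabilise positive charge at C4 and C1, and by the acidity of the C2 and C3 hydrogens. Tetralin 12 has three stereocentres, none of which has to be controlled.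

**12 to 10.** The C2–C3 bond is cut. The neighbouring cuts are weaker. A Friedel–Crafts closure of C1–C8a would need an acyclic 1,4-diketone made by cross-coupling two different enolates. A C3–C4 or C1–C2 closure would need one alpha carbon turned into an electrophile in the presence of a second, nearly identical ketone. The C2–C3 cut instead uses both ketones as equal activating groups. It gives diketone 10, whose two arms end in the same aryl ketone and hang from adjacent carbons of ring A. The forward step is an intramolecular oxidative coupling through dienolate 11. It must favour six-membered closure over intermolecular coupling.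

**10 to 6 and 9 (9 to 7 and 8).** The C4–C4a bond is cut. A Heck reaction of aryl bromide 6 with vinyl carbinol 9 attaches the three-carbon arm and delivers the saturated ketone in the same operation, with no separate redox step. Carbinol 9 comes in one step from aldehyde 7 and vinyl Grignard reagent 8. The forward reaction has to insert an unactivated alkene into a hindered, electron-rich arylpalladium.

**6 to 4 and 5.** The bond from C1 to the 4-methoxyphenyl ring is cut, giving enone 4 and boronic acid 5. Rhodium-catalysed conjugate addition tolerates the aryl bromide that is needed next. The order matters. If the ketone arm were installed first, its enolate could add to the enone in a five-membered intramolecular Michael reaction under the basic conditions. With the addition first, no such pathway exists.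

**4 to 1 and 2.** The C1–C2 bond (the enone double bond) is cut by an aldol condensation through adduct 3. Aldehyde 1 cannot enolise and already carries the bromine ortho to the future C1, and ketone 2 is the first resorcinol unit. Both are commercial.

## Roads not taken

**Alternative 1:** This road cuts C1–C8a, C2–C3 and C4–C4a at once, with the two ketones masked as a cyclic ether.

- **Forward step.** Pd2(dba)3 (zerovalent palladium) would cocyclise the aryne released by CsF from silyl triflate A2 with diyne ether A3. This gives dihydronaphthofuran A1, whose ether ring must then be oxidised open to 14.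
- **Merits.** Three C–C bonds form and ring B arrives aromatic in one convergent step, and the symmetric aryne raises no regiochemical question. In bonds per step this road is clearly better than the chosen one.
- **Weak points.** A3 is an unsymmetrical ether of two secondary carbinols that are each benzylic, propargylic and attached to a 2,4-dimethoxyphenyl ring, so ionisation and scrambling threaten its assembly. One alkyne must be terminal to leave C4 unsubstituted, and it is acidic toward fluoride and reactive toward the aryne. Aryne trimerisation and diyne self-cyclisation compete in the three-component step. Opening the ether needs oxidation at both benzylic C–H bonds, through an ortho-quinoid furan, beside four electron-rich arenes.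
- **Comparison.** The step count is similar. The chosen plan forms one C–C bond in its key step and needs a dehydrogenation, but it uses only robust two-component reactions on cheap materials, and its oxidation-level adjustment is better precedented than the ether opening.

**Alternative 2:** This road cuts the four C–C bonds that make the two outer resorcinol rings.

- **Forward step.** Two molecules of diene A6 would add to the two ethynyl ketones of A5. Loss of methanol and of the silyl group would give A4, and five ether cleavages would complete 15.
- **Merits.** The polarised diene adds with reliable regiochemistry under neutral thermal conditions. The endgame is milder, with two fewer ethers to cleave and no dehydrogenation.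
- **Weak points.** The key step builds the cheapest part of the molecule, rings that compounds 2 and 7 supply ready-made. The real problem, the 1-aryl-2,3-diacylnaphthalene core, is left unsolved inside A5. A5 is a pair of adjacent, hindered ynones, which are strong Michael acceptors prone to intramolecular reaction, and its own synthesis would be longer than the whole chosen route.
- **Comparison.** The chosen plan sets against the milder endgame the fact that its key step forms the crowded C2–C3 bond itself.

**Alternative 3:** This road cuts C1–C8a and C4–C4a in a Diels–Alder sense.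

- **Forward step.** The aryne from A2 would add across the alpha carbons of furan A8 to give the 1,4-epoxide A7. Removal of the bridging oxygen would give 14.
- **Merits.** The step is convergent and regiochemically unambiguous. A7 is only one deoxygenation from the aromatic core, which is potentially a shorter endgame than the chosen one.
- **Weak points.** A8 carries two acyl groups on its beta carbons and an aryl group at the reacting alpha carbon. It is an electron-poor, hindered diene for an electrophilic aryne. It also needs several steps to make, most naturally from a 1,4-dicarbonyl precursor. The usual deoxygenating reagents (TiCl4 with Zn, Fe2(CO)9, Me3SiI) also attack aryl ketones and the ene-dione of A7. Acid diverts such epoxides to naphthols.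
- **Comparison.** In the chosen plan the ketones are the groups that drive the key step. Here they are liabilities in both the cycloaddition and the deoxygenation.

Key step: step 5

## Route

Remark: the target is achiral. Compounds 6, 9 and 10 are handled as racemates and 12 as whatever diastereomer mixture forms, since step 6 removes every stereocentre. Target numbering (C1–C4, ring A) is used for all intermediates.

Step 1
Reactants: 1 2-bromo-4,5-dimethoxybenzaldehyde; 2 1-(2,4-dimethoxyphenyl)ethanone
Product: 4 (E)-3-(2-bromo-4,5-dimethoxyphenyl)-1-(2,4-dimethoxyphenyl)prop-2-en-1-one, via beta-hydroxy ketone 3 (not isolated)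
Conditions: KOH (aq), EtOH, rt
Reagents that add atoms: none
Why: Claisen–Schmidt aldol condensation: the aldehyde cannot enolise, the methyl ketone enolate adds to it, and E1cB loss of water from 3 gives the conjugated (E)-enone.

Step 2
Reactants: 4 (E)-3-(2-bromo-4,5-dimethoxyphenyl)-1-(2,4-dimethoxyphenyl)prop-2-en-1-one; 5 4-methoxyphenylboronic acid
Product: 6 rac-3-(2-bromo-4,5-dimethoxyphenyl)-1-(2,4-dimethoxyphenyl)-3-(4-methoxyphenyl)propan-1-one
Conditions: [RhCl(cod)]2 (3 mol %), KOH (0.5 equiv), 1,4-dioxane/H2O (10:1), 50 °C
Reagents that add atoms: none
Why: Rhodium-catalysed conjugate addition of an arylboronic acid (Hayashi–Miyaura type): aryl transfer from boron to monovalent rhodium, enone insertion and hydrolysis of the rhodium enolate; the aryl bromide is inert to monovalent rhodium here, and C1 forms as a racemate because the diene ligand is achiral.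

Step 3
Reactants: 7 2,4-dimethoxybenzaldehyde; 8 vinylmagnesium bromide
Product: 9 rac-1-(2,4-dimethoxyphenyl)prop-2-en-1-ol
Conditions: THF, 0 °C; then H2O
Reagents that add atoms: none
Why: Grignard 1,2-addition to a non-enolisable aldehyde; the acid-labile carbinol is quenched without acid and used promptly, and it is racemic because nothing directs the facial attack.

Step 4
Reactants: 6 rac-3-(2-bromo-4,5-dimethoxyphenyl)-1-(2,4-dimethoxyphenyl)-3-(4-methoxyphenyl)propan-1-one; 9 rac-1-(2,4-dimethoxyphenyl)prop-2-en-1-ol
Product: 10 rac-3-[2-[3-(2,4-dimethoxyphenyl)-3-oxopropyl]-4,5-dimethoxyphenyl]-1-(2,4-dimethoxyphenyl)-3-(4-methoxyphenyl)propan-1-one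
Conditions: Pd(OAc)2 (5 mol %), Bu4NCl, NaHCO3, DMF, 90 °C
Reagents that add atoms: none
Why: Heck reaction of an aryl bromide with a secondary allylic alcohol under Jeffery conditions: the arylpalladium adds to the terminal alkene carbon and beta-hydride elimination takes the carbinol hydrogen, so the saturated aryl ketone arm is delivered directly; the centre at C1 is untouched.

Step 5
Reactants: 10 rac-3-[2-[3-(2,4-dimethoxyphenyl)-3-oxopropyl]-4,5-dimethoxyphenyl]-1-(2,4-dimethoxyphenyl)-3-(4-methoxyphenyl)propan-1-one
Product: 12 rac-[(1R,2S,3S)-6,7-dimethoxy-1-(4-methoxyphenyl)-1,2,3,4-tetrahydronaphthalene-2,3-diyl]bis[(2,4-dimethoxyphenyl)methanone] (1,2-trans, 2,3-trans), via dilithium dienolate 11 (not isolated)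
Conditions: LiN(iPr)2 (2.3 equiv), THF, −78 °C (10 added slowly, ca. 0.01 M); then CuCl2 (2.4 equiv), DMF, −78 → 0 °C
Reagents that add atoms: none
Why: Two equivalents of LiN(iPr)2 remove one proton from each alpha-methylene group (C2 and C3), the only enolisable positions, to give the dilithium (Z,Z)-dienolate 11. Divalent copper oxidises one enolate by one electron to an alpha-keto radical, which adds to the alpha carbon of the second enolate in a 6-exo-trig closure of ring B; the resulting ketyl radical anion gives a second electron to CuCl2 and the 1,4-diketone 12 results. The closest known reaction type is the intramolecular oxidative coupling of ketone dienolates with CuCl2 or FeCl3 to give cyclic 1,4-diketones. The new centres C2 and C3 are set relative to C1 in a chair-like transition state with the 4-methoxyphenyl group and both enolate units pseudo-equatorial, which should favour the all-trans isomer, and both remain epimerisable alpha to their ketones; step 6 erases all three, so any mixture is carried on. The step needs ring closure to win over intermolecular coupling and alpha-chlorination, which the ortho placement of the two arms on ring A, the six-membered transition state and high dilution secure. It also needs the dienolate to form before a mono-enolate can add to the other ketone in an aldol sense, which slow addition of 10 to excess base at −78 °C secures.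

Step 6
Reactants: 12 rac-[(1R,2S,3S)-6,7-dimethoxy-1-(4-methoxyphenyl)-1,2,3,4-tetrahydronaphthalene-2,3-diyl]bis[(2,4-dimethoxyphenyl)methanone]
Product: 14 [6,7-dimethoxy-1-(4-methoxyphenyl)naphthalene-2,3-diyl]bis[(2,4-dimethoxyphenyl)methanone], via dihydronaphthalene 13 (not isolated)
Conditions: DDQ (3 equiv), 1,4-dioxane, reflux
Reagents that add atoms: none
Why: Quinone dehydrogenation of an aryltetralin to an arylnaphthalene: hydride abstraction at C1 (diaryl-stabilised, para-methoxy-assisted cation) and loss of the acidic C2 proton gives 13, and a second hydride abstraction at C4 with loss of the C3 proton aromatises ring B and removes all stereocentres.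

Step 7
Reactants: 14 [6,7-dimethoxy-1-(4-methoxyphenyl)naphthalene-2,3-diyl]bis[(2,4-dimethoxyphenyl)methanone]
Product: 15 [6,7-dihydroxy-1-(4-hydroxyphenyl)naphthalene-2,3-diyl]bis[(2,4-dihydroxyphenyl)methanone]
Conditions: BBr3 (14 equiv), CH2Cl2, −78 °C → rt; then ice/H2O
Reagents that add atoms: none
Why: Lewis-acid cleavage of aryl methyl ethers: boron coordinates each ether oxygen and bromide attacks the methyl group, the two ortho-methoxy groups reacting first through chelation to the carbonyls; hydrolysis of the aryl borates releases the seven phenols.

## Compound list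

1 | 2-bromo-4,5-dimethoxybenzaldehyde | COc1cc(Br)c(C=O)cc1OC | starting material
2 | 1-(2,4-dimethoxyphenyl)ethanone | COc1ccc(C(C)=O)c(OC)c1 | starting material
3 | rac-3-(2-bromo-4,5-dimethoxyphenyl)-1-(2,4-dimethoxyphenyl)-3-hydroxypropan-1-one (one enantiomer drawn) | COc1ccc(C(=O)C[C@H](O)c2cc(OC)c(OC)cc2Br)c(OC)c1 | intermediate
4 | (E)-3-(2-bromo-4,5-dimethoxyphenyl)-1-(2,4-dimethoxyphenyl)prop-2-en-1-one | COc1ccc(C(=O)/C=C/c2cc(OC)c(OC)cc2Br)c(OC)c1 | intermediate
5 | 4-methoxyphenylboronic acid | COc1ccc(cc1)B(O)O | starting material
6 | rac-3-(2-bromo-4,5-dimethoxyphenyl)-1-(2,4-dimethoxyphenyl)-3-(4-methoxyphenyl)propan-1-one (one enantiomer drawn) | COc1ccc(cc1)[C@H](c1cc(OC)c(OC)cc1Br)CC(=O)c1ccc(OC)cc1OC | intermediate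
7 | 2,4-dimethoxybenzaldehyde | COc1ccc(C=O)c(OC)c1 | starting material
8 | vinylmagnesium bromide | C=C[Mg]Br | starting material
9 | rac-1-(2,4-dimethoxyphenyl)prop-2-en-1-ol (one enantiomer drawn) | C=C[C@H](O)c1ccc(OC)cc1OC | intermediate
10 | rac-3-[2-[3-(2,4-dimethoxyphenyl)-3-oxopropyl]-4,5-dimethoxyphenyl]-1-(2,4-dimethoxyphenyl)-3-(4-methoxyphenyl)propan-1-one (one enantiomer drawn) | COc1ccc(cc1)[C@H](c1cc(OC)c(OC)cc1CCC(=O)c1ccc(OC)cc1OC)CC(=O)c1ccc(OC)cc1OC | intermediate
11 | dilithium (Z,Z)-dienolate of 10, enolised toward C2 and C3 (racemic, one enantiomer drawn) | COc1ccc(cc1)[C@H](c1cc(OC)c(OC)cc1C/C=C(\O[Li])c1ccc(OC)cc1OC)/C=C(\O[Li])c1ccc(OC)cc1OC | intermediate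
12 | rac-[(1R,2S,3S)-6,7-dimethoxy-1-(4-methoxyphenyl)-1,2,3,4-tetrahydronaphthalene-2,3-diyl]bis[(2,4-dimethoxyphenyl)methanone] (all-trans, one enantiomer drawn) | COc1ccc(cc1)[C@H]1[C@H](C(=O)c2ccc(OC)cc2OC)[C@@H](C(=O)c2ccc(OC)cc2OC)Cc2cc(OC)c(OC)cc21 | intermediate
13 | rac-[6,7-dimethoxy-1-(4-methoxyphenyl)-3,4-dihydronaphthalene-2,3-diyl]bis[(2,4-dimethoxyphenyl)methanone] (C1=C2 double bond in target numbering, one enantiomer drawn) | COc1ccc(cc1)C1=C(C(=O)c2ccc(OC)cc2OC)[C@@H](C(=O)c2ccc(OC)cc2OC)Cc2cc(OC)c(OC)cc21 | intermediate
14 | [6,7-dimethoxy-1-(4-methoxyphenyl)naphthalene-2,3-diyl]bis[(2,4-dimethoxyphenyl)methanone] | COc1ccc(cc1)-c1c(C(=O)c2ccc(OC)cc2OC)c(C(=O)c2ccc(OC)cc2OC)cc2cc(OC)c(OC)cc12 | intermediate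
15 | [6,7-dihydroxy-1-(4-hydroxyphenyl)naphthalene-2,3-diyl]bis[(2,4-dihydroxyphenyl)methanone] | O=C(c1ccc(O)cc1O)c1cc2cc(O)c(O)cc2c(-c2ccc(O)cc2)c1C(=O)c1ccc(O)cc1O | target

## Step count and risks

Total: 7 steps. Longest linear sequence: 6 steps (steps 1, 2, 4, 5, 6, 7 from 1); step 3 is a one-step branch that supplies 9.

**Step 5 (key step).** Deprotonation may be incomplete, so that a mono-enolate adds to the other ketone in a seven-membered aldol closure. During oxidation, alpha-chlorination by CuCl2 or intermolecular coupling may compete with ring closure. Over-oxidation of the product through its own dienolate would do no harm, because that material also converges on 14 in step 6. The fallback sets out from 10 and returns at 12. Soft enolisation (Me3SiOTf, Et3N, CH2Cl2, 0 °C) gives the bis(trimethylsilyl enol ether) F1 without any strongly basic dienolate. One-electron oxidation of F1 with (NH4)2Ce(NO3)6 (tetravalent cerium) and NaHCO3 in MeCN at −10 °C generates an enol ether radical cation that closes onto the second enol ether and, after loss of the silyl groups, gives 12.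

**Step 4.** Insertion of the unactivated allylic alcohol into the hindered, electron-rich arylpalladium may be slow. Intramolecular C–H arylation of the neighbouring 4-methoxyphenyl ring, or hydrodebromination through oxidation of the alcohol, could then take over. Beta-hydride elimination away from the carbinol carbon is a further leak. The fallback sets out from 9 and 6 and returns at 10. Carbinol 9 is oxidised with MnO2 (CH2Cl2, rt) to 1-(2,4-dimethoxyphenyl)prop-2-en-1-one F2, an activated acceptor that inserts faster and can eliminate in only one direction. Its Heck reaction with 6 (Pd(OAc)2, Bu4NCl, NaHCO3, DMF, 60 °C) gives the (E)-enone F3. Conjugate reduction of the new double bond (H2, Pd/C, EtOAc, or [(Ph3P)CuH]6) gives 10.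

**Step 6.** Dehydrogenation may stall at the dihydronaphthalene stage, or the four electron-rich methoxyarenes may undergo oxidative side reactions with the quinone at reflux. The fallback sets out from 12 and returns at 14. Double deprotonation at C2 and C3 (LiN(iPr)2, THF, −78 °C) and oxidation of the conjugated dienolate with I2 gives the 1,4-dihydronaphthalene ene-dione F4. F4 loses its doubly activated C1 and C4 hydrogens to MnO2 in CH2Cl2 at room temperature to give 14.

**Step 7.** Cleavage may stop short, because boron held in the chelated ortho-oxygen and carbonyl pocket deactivates the para-methoxy groups. A liberated ortho-phenol may also close onto the neighbouring ketone under the Lewis acid. The fallback sets out from 14 and returns at 15. BCl3 (CH2Cl2, 0 °C) removes only the two chelated ortho-methyl groups and gives [6,7-dimethoxy-1-(4-methoxyphenyl)naphthalene-2,3-diyl]bis[(2-hydroxy-4-methoxyphenyl)methanone] F5. The remaining five ethers are then cleaved by chloride attack in molten pyridinium chloride at 190 °C under argon, a medium that is not Lewis acidic, to give 15.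

## Further compounds

F1 | step 5 | bis(trimethylsilyl enol ether) of 10, both enol ethers Z (racemic, one enantiomer drawn) | COc1ccc(cc1)[C@H](c1cc(OC)c(OC)cc1C/C=C(\O[Si](C)(C)C)c1ccc(OC)cc1OC)/C=C(\O[Si](C)(C)C)c1ccc(OC)cc1OC
F2 | step 4 | 1-(2,4-dimethoxyphenyl)prop-2-en-1-one | C=CC(=O)c1ccc(OC)cc1OC
F3 | step 4 | rac-(E)-3-[2-[3-(2,4-dimethoxyphenyl)-1-(4-methoxyphenyl)-3-oxopropyl]-4,5-dimethoxyphenyl]-1-(2,4-dimethoxyphenyl)prop-2-en-1-one (one enantiomer drawn) | COc1ccc(cc1)[C@H](c1cc(OC)c(OC)cc1/C=C/C(=O)c1ccc(OC)cc1OC)CC(=O)c1ccc(OC)cc1OC
F4 | step 6 | rac-[6,7-dimethoxy-1-(4-methoxyphenyl)-1,4-dihydronaphthalene-2,3-diyl]bis[(2,4-dimethoxyphenyl)methanone] (one enantiomer drawn) | COc1ccc(cc1)[C@H]1C(C(=O)c2ccc(OC)cc2OC)=C(C(=O)c2ccc(OC)cc2OC)Cc2cc(OC)c(OC)cc21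
F5 | step 7 | [6,7-dimethoxy-1-(4-methoxyphenyl)naphthalene-2,3-diyl]bis[(2-hydroxy-4-methoxyphenyl)methanone] | COc1ccc(cc1)-c1c(C(=O)c2ccc(OC)cc2O)c(C(=O)c2ccc(OC)cc2O)cc2cc(OC)c(OC)cc12
A1 | alternative 1 | 1,3-bis(2,4-dimethoxyphenyl)-6,7-dimethoxy-4-(4-methoxyphenyl)-1,3-dihydronaphtho[2,3-c]furan (one diastereomer drawn) | COc1ccc(cc1)-c1c2[C@@H](O[C@H](c2cc2cc(OC)c(OC)cc12)c1ccc(OC)cc1OC)c1ccc(OC)cc1OC
A2 | alternative 1 | 4,5-dimethoxy-2-(trimethylsilyl)phenyl trifluoromethanesulfonate | COc1cc(OS(=O)(=O)C(F)(F)F)c(cc1OC)[Si](C)(C)C
A3 | alternative 1 | 1-[1-[[1-(2,4-dimethoxyphenyl)prop-2-yn-1-yl]oxy]-3-(4-methoxyphenyl)prop-2-yn-1-yl]-2,4-dimethoxybenzene (one diastereomer drawn) | COc1ccc(cc1)C#C[C@@H](O[C@H](C#C)c1ccc(OC)cc1OC)c1ccc(OC)cc1OC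
A4 | alternative 2 | [6,7-dimethoxy-1-(4-methoxyphenyl)naphthalene-2,3-diyl]bis[(4-hydroxy-2-methoxyphenyl)methanone] | COc1ccc(cc1)-c1c(C(=O)c2ccc(O)cc2OC)c(C(=O)c2ccc(O)cc2OC)cc2cc(OC)c(OC)cc12
A5 | alternative 2 | 1,1'-[6,7-dimethoxy-1-(4-methoxyphenyl)naphthalene-2,3-diyl]bis(prop-2-yn-1-one) | COc1ccc(cc1)-c1c(C(=O)C#C)c(C(=O)C#C)cc2cc(OC)c(OC)cc12
A6 | alternative 2 | 1,1-dimethoxy-3-(trimethylsilyloxy)buta-1,3-diene | COC(OC)=CC(=C)O[Si](C)(C)C
A7 | alternative 3 | rac-[6,7-dimethoxy-1-(4-methoxyphenyl)-1,4-dihydro-1,4-epoxynaphthalene-2,3-diyl]bis[(2,4-dimethoxyphenyl)methanone] (one enantiomer drawn) | COc1ccc(cc1)[C@@]12O[C@@H](C(C(=O)c3ccc(OC)cc3OC)=C1C(=O)c1ccc(OC)cc1OC)c1cc(OC)c(OC)cc12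
A8 | alternative 3 | [2-(4-methoxyphenyl)furan-3,4-diyl]bis[(2,4-dimethoxyphenyl)methanone] | COc1ccc(cc1)-c1occ(C(=O)c2ccc(OC)cc2OC)c1C(=O)c1ccc(OC)cc1OC
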